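## Retrosynthetic overview

1. The target is reached by acetylation and C2-selective 1,2-reduction of a bicyclo[3.2.1]oct-3-ene-2,8-dione.
2. Key step: that dione comes from a cationic ring expansion of a cyclobutane (bicyclo[4.2.0]octenedione to bicyclo[3.2.1]octenedione). The benzylic carbon migrates, the O-methyl group is relayed, and the five-membered ketone ring is closed last.
3. The cyclobutane comes from a catalytic enantioselective formal [2+2] addition of (E)-isoelemicin to 5-allyl-2,3-dimethoxy-1,4-benzoquinone, which sets the quaternary allyl centre and the CHMe centre.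
4. The quinone comes from squaric acid and pent-1-en-4-yne (esterification, acetylide addition, thermal quinone formation). (E)-Isoelemicin comes from 4-chlorophenol and (E)-propenylboronic acid (bromination, methoxylation/methylation, cross-coupling).
5. Ring order: quinone six-membered ring (from the four-membered squarate), then the cyclobutane, then the five-membered ring by expansion of the cyclobutane.

Assumption: the (R)-configured oxazaborolidinium catalyst is taken to give the (1S,8S) cyclobutane series in step 7; if the facial sense proves opposite, the (S)-catalyst is used with nothing else changed.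

## Route

Step 1
Reactants: 1 4-chlorophenol
Product: 2 2,6-dibromo-4-chlorophenol
Conditions: Br2 (2.1 equiv), AcOH, 0 °C → rt
Reagents that add atoms: bromine, BrBr
Why: Electrophilic aromatic bromination; the hydroxyl group directs to both ortho positions because the para position is blocked by chlorine.

Step 2
Reactants: 2 2,6-dibromo-4-chlorophenol
Product: 4 5-chloro-1,2,3-trimethoxybenzene, via sodium 4-chloro-2,6-dimethoxyphenolate 3 (not isolated)
Conditions: NaOCH3 (6 equiv), CuCl (10 mol%), DMF/CH3OH, 110 °C; then (CH3O)2SO2, 50 °C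
Reagents that add atoms: sodium methoxide, C[O-].[Na+]; dimethyl sulfate, COS(=O)(=O)OC
Why: Copper-catalysed Ullmann-type methoxylation replaces only the two aryl bromides (the aryl chloride is inert here), and the phenolate is then O-methylated in the same pot (Williamson etherification).

Step 3
Reactants: 4 5-chloro-1,2,3-trimethoxybenzene; 5 (E)-prop-1-en-1-ylboronic acid
Product: 6 1,2,3-trimethoxy-5-[(1E)-prop-1-en-1-yl]benzene ((E)-isoelemicin)
Conditions: Pd(OAc)2 (2 mol%), 2-dicyclohexylphosphino-2′,6′-dimethoxybiphenyl (4 mol%), K3PO4, toluene/H2O, 100 °C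
Reagents that add atoms: none
Why: Suzuki–Miyaura coupling; the dialkylbiarylphosphine ligand activates the electron-rich aryl chloride and the (E)-alkene geometry of the boronic acid is retained.

Step 4
Reactants: 7 squaric acid (3,4-dihydroxycyclobut-3-ene-1,2-dione)
Product: 8 dimethyl squarate (3,4-dimethoxycyclobut-3-ene-1,2-dione)
Conditions: HC(OCH3)3, CH3OH, reflux
Reagents that add atoms: methanol, CO; trimethyl orthoformate, COC(OC)OC
Why: Esterification of the vinylogous acid with methanol, driven to completion by the orthoformate as water scavenger.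

Step 5
Reactants: 8 dimethyl squarate; 9 pent-1-en-4-yne
Product: 11 4-hydroxy-2,3-dimethoxy-4-(pent-4-en-1-yn-1-yl)cyclobut-2-en-1-one (racemic), via lithium pent-4-en-1-yn-1-ide 10 (not isolated)
Conditions: n-C4H9Li, THF, −78 °C; then 8, −78 °C; H2O quench
Reagents that add atoms: none
Why: Kinetic deprotonation of the terminal alkyne followed by 1,2-addition of the acetylide to one squarate carbonyl (standard squarate chemistry); the racemic carbinol centre is destroyed in the next step.

Step 6
Reactants: 11 4-hydroxy-2,3-dimethoxy-4-(pent-4-en-1-yn-1-yl)cyclobut-2-en-1-one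
Product: 12 2,3-dimethoxy-5-(prop-2-en-1-yl)cyclohexa-2,5-diene-1,4-dione
Conditions: p-xylene, 138 °C, 1 h
Reagents that add atoms: none
Why: Moore rearrangement; thermal opening of the 4-alkynyl-4-hydroxycyclobutenone to an alkynylketene, ring closure and hydrogen transfer give the 5-substituted 2,3-dimethoxybenzoquinone (used here only to prepare the quinone partner).

Step 7
Reactants: 12 2,3-dimethoxy-5-(prop-2-en-1-yl)cyclohexa-2,5-diene-1,4-dione; 6 (E)-isoelemicin
Product: 13 (1S,6R,7S,8S)-3,4-dimethoxy-8-methyl-1-(prop-2-en-1-yl)-7-(3,4,5-trimethoxyphenyl)bicyclo[4.2.0]oct-3-ene-2,5-dione (cis-fused; methyl syn to the six-membered ring, aryl trans to methyl)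
Conditions: (R)-1-(2-methylphenyl)-3,3-diphenyltetrahydro-1H,3H-pyrrolo[1,2-c][1,3,2]oxazaborole·HN(SO2CF3)2, i.e. [C24H25BNO][N(SO2CF3)2] (20 mol%), CH2Cl2, −78 → −40 °C; Et3N quench at −78 °C
Reagents that add atoms: none
Why: Proposed new method: the protonated oxazaborolidine should bind the only carbonyl of 12 that has an α C–H (C1=O, lone pair syn to H-6, as in its quinone Diels–Alder complexes), so the CHMe terminus of 6 attacks the allyl-bearing C5 (the other β carbon, C3, is deactivated as a vinylogous ester) on the face left open by the catalyst aryl group, and the resulting 3,4,5-trimethoxybenzyl cation/boron enolate collapses at the enolate carbon C6 at low temperature to the cis-fused trans-aryl/methyl cyclobutane (aromatisation is impossible because C5 is quaternary), which sets the quaternary centre and the CHMe centre in absolute terms; closest known reactions are the Lewis-acid-promoted (TiCl4/Ti(OiPr)4, also with chiral diol ligands) formal [2+2] cycloaddition of 2-alkoxy-1,4-benzoquinones with (E)-propenylarenes and oxazaborolidinium-catalysed enantioselective quinone Diels–Alder and quinone/enol ether [3+2] cycloadditions.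

Step 8
Reactants: 13 (1S,6R,7S,8S)-3,4-dimethoxy-8-methyl-1-(prop-2-en-1-yl)-7-(3,4,5-trimethoxyphenyl)bicyclo[4.2.0]oct-3-ene-2,5-dione
Product: 14 (1R,5S,6S,7R)-1,3-dimethoxy-6-methyl-5-(prop-2-en-1-yl)-7-(3,4,5-trimethoxyphenyl)bicyclo[3.2.1]oct-3-ene-2,8-dione (6-exo-methyl, 7-endo-aryl)
Conditions: CF3SO3CH3 (10 mol%), 2,6-di-tert-butyl-4-methylpyridine (5 mol%), CH2Cl2, −40 → 0 °C; Et3N, aq NaHCO3
Reagents that add atoms: none
Why: Proposed new method: CF3SO3CH3 O-methylates the vinylogous-ester carbonyl C5=O next to the ring-fusion C–H, the dialkoxyallyl cation so formed lets the strained benzylic C6–C7 bond ionise to a 3,4,5-trimethoxybenzyl cation, which is recaptured by the methoxy-activated enol-ether carbon C3 (five-membered ring closure, aryl forced trans to the fixed methyl and therefore endo, C1 and C7 of 14 set by the ring), and the bicyclic methyloxocarbenium ion hands its O-methyl to C5=O of the next molecule of 13 (chain), so the cyclobutane is isomerised to 14 with no net reagent; closest known reactions are the acid- or TiCl4-induced rearrangement of quinone–propenylarene cyclobutane adducts to bicyclo[3.2.1]oct-3-ene-2,8-diones and alkyl-triflate-catalysed alkyl-relay isomerisations of imidates (O→N methyl transfer).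

Step 9
Reactants: 14 (1R,5S,6S,7R)-1,3-dimethoxy-6-methyl-5-(prop-2-en-1-yl)-7-(3,4,5-trimethoxyphenyl)bicyclo[3.2.1]oct-3-ene-2,8-dione
Product: 15 (1S,2R,5S,6S,7R)-2-hydroxy-1,3-dimethoxy-6-methyl-5-(prop-2-en-1-yl)-7-(3,4,5-trimethoxyphenyl)bicyclo[3.2.1]oct-3-en-8-one (hydroxyl anti to the C8 bridge)
Conditions: NaBH4 (1.0 equiv), CeCl3·7H2O (1.2 equiv), CH3OH, −78 °C; aq NaHCO3
Reagents that add atoms: none
Why: Luche reduction; the cerium-activated conjugated C2 ketone is expected to be reduced 1,2 in preference to the C8 ketone (between two fully substituted bridgeheads, reversibly masked as its hemiketal in CH3OH), and hydride enters from the face syn to the C8 bridge because the other face is covered by the endo aryl group, giving the (2R)-alcohol.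

Step 10
Reactants: 15 (1S,2R,5S,6S,7R)-2-hydroxy-1,3-dimethoxy-6-methyl-5-(prop-2-en-1-yl)-7-(3,4,5-trimethoxyphenyl)bicyclo[3.2.1]oct-3-en-8-one
Product: 16 (1S,2R,5S,6S,7R)-1,3-dimethoxy-6-methyl-8-oxo-5-(prop-2-en-1-yl)-7-(3,4,5-trimethoxyphenyl)bicyclo[3.2.1]oct-3-en-2-yl acetate (CNP0181407.1)
Conditions: Ac2O, pyridine, 4-(dimethylamino)pyridine (5 mol%), CH2Cl2, 0 °C → rt
Reagents that add atoms: acetic anhydride, CC(=O)OC(C)=O
Why: Nucleophile-catalysed acylation of the secondary alcohol; no stereocentre is touched and the enol ether, ketone and allyl group are inert.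

## Compound list

1 | 4-chlorophenol | Oc1ccc(Cl)cc1 | starting material
2 | 2,6-dibromo-4-chlorophenol | Oc1c(Br)cc(Cl)cc1Br | intermediate
3 | sodium 4-chloro-2,6-dimethoxyphenolate | [Na+].[O-]c1c(OC)cc(Cl)cc1OC | intermediate (not isolated)
4 | 5-chloro-1,2,3-trimethoxybenzene | COc1cc(Cl)cc(OC)c1OC | intermediate
5 | (E)-prop-1-en-1-ylboronic acid | C/C=C/B(O)O | starting material
6 | 1,2,3-trimethoxy-5-[(1E)-prop-1-en-1-yl]benzene ((E)-isoelemicin) | C/C=C/c1cc(OC)c(OC)c(OC)c1 | intermediate
7 | squaric acid (3,4-dihydroxycyclobut-3-ene-1,2-dione) | OC1=C(O)C(=O)C1=O | starting material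
8 | dimethyl squarate (3,4-dimethoxycyclobut-3-ene-1,2-dione) | COC1=C(OC)C(=O)C1=O | intermediate
9 | pent-1-en-4-yne | C=CCC#C | starting material
10 | lithium pent-4-en-1-yn-1-ide | [Li+].[C-]#CCC=C | intermediate (not isolated)
11 | 4-hydroxy-2,3-dimethoxy-4-(pent-4-en-1-yn-1-yl)cyclobut-2-en-1-one (racemic) | C=CCC#CC1(O)C(OC)=C(OC)C1=O | intermediate
12 | 2,3-dimethoxy-5-(prop-2-en-1-yl)cyclohexa-2,5-diene-1,4-dione | C=CCC1=CC(=O)C(OC)=C(OC)C1=O | intermediate
13 | (1S,6R,7S,8S)-3,4-dimethoxy-8-methyl-1-(prop-2-en-1-yl)-7-(3,4,5-trimethoxyphenyl)bicyclo[4.2.0]oct-3-ene-2,5-dione | C=CC[C@]12[C@H](C(=O)C(OC)=C(OC)C1=O)[C@@H](c1cc(OC)c(OC)c(OC)c1)[C@@H]2C | intermediate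
14 | (1R,5S,6S,7R)-1,3-dimethoxy-6-methyl-5-(prop-2-en-1-yl)-7-(3,4,5-trimethoxyphenyl)bicyclo[3.2.1]oct-3-ene-2,8-dione | C=CC[C@]12C=C(OC)C(=O)[C@](OC)(C1=O)[C@@H](c1cc(OC)c(OC)c(OC)c1)[C@@H]2C | intermediate
15 | (1S,2R,5S,6S,7R)-2-hydroxy-1,3-dimethoxy-6-methyl-5-(prop-2-en-1-yl)-7-(3,4,5-trimethoxyphenyl)bicyclo[3.2.1]oct-3-en-8-one | C=CC[C@]12C=C(OC)[C@@H](O)[C@](OC)(C1=O)[C@@H](c1cc(OC)c(OC)c(OC)c1)[C@@H]2C | intermediate
16 | (1S,2R,5S,6S,7R)-1,3-dimethoxy-6-methyl-8-oxo-5-(prop-2-en-1-yl)-7-(3,4,5-trimethoxyphenyl)bicyclo[3.2.1]oct-3-en-2-yl acetate | C=CC[C@]12C=C(OC)[C@@H](OC(C)=O)[C@](OC)(C1=O)[C@@H](c1cc(OC)c(OC)c(OC)c1)[C@@H]2C | target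

## Step count and risks

Total steps: 10. Longest linear sequence: 7 steps (steps 1, 2, 3, 7, 8, 9, 10; the squaric acid branch, steps 4, 5, 6, 7, 8, 9, 10, is equally long).

The three steps most likely to fail:

**Step 7 (proposed new method).** Risks: the other quinone carbonyl may be activated instead (attack at the C–H carbon C6), the zwitterion may close directly to five-membered products, or the enantioselectivity may be low. Fallback with known chemistry, setting out from 12 (with 6) and coming back at 14: reduce 12 with Na2S2O4 (EtOAc/H2O) to 2,3-dimethoxy-5-(prop-2-en-1-yl)benzene-1,4-diol F1. Monomethylate the less hindered hydroxyl ((CH3O)2SO2 1.0 equiv, K2CO3, acetone) to 2,3,4-trimethoxy-6-(prop-2-en-1-yl)phenol F2. Oxidise with PhI(OAc)2 in CH3OH to the quinone monoketal 2,3,4,4-tetramethoxy-6-(prop-2-en-1-yl)cyclohexa-2,5-dien-1-one F3, in which only the required carbonyl position can ionise. Condense F3 with 6 under acid (CF3SO3Si(CH3)3 or 2,4,6-trinitrobenzenesulfonic acid, CH3CN, −30 °C), the known cationic quinone-ketal/propenylarene condensation. This gives the racemic dione, that is 14 together with its (1S,5R,6R,7S)-enantiomer F4. The two are separated by preparative HPLC on a chiral stationary phase, and the route continues from 14; 13 and step 8 are bypassed.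

**Step 8 (proposed new method).** Risks: the methyl relay may not propagate, or the cation may be trapped on oxygen to give a hydrobenzofuranone. Fallback with known chemistry, setting out from 13 and coming back at 14: treat 13 with TiCl4 (2 equiv, CH2Cl2, −78 → 0 °C), the known Lewis-acid rearrangement of such cyclobutanes. The oxocarbenium methyl group is lost as CH3Cl and the product is the diosphenol (1R,5S,6S,7R)-3-hydroxy-1-methoxy-6-methyl-5-(prop-2-en-1-yl)-7-(3,4,5-trimethoxyphenyl)bicyclo[3.2.1]oct-3-ene-2,8-dione F5. O-Methylation of the enol ((CH3O)2SO2, K2CO3, acetone) then gives 14.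

**Step 9.** Risk: the strained C8 ketone may be reduced competitively. Fallback setting out from 14 and coming back at 16: reduce both carbonyls with excess NaBH4 (CH3OH, 0 °C) to 1,3-dimethoxy-6-methyl-5-(prop-2-en-1-yl)-7-(3,4,5-trimethoxyphenyl)bicyclo[3.2.1]oct-3-ene-2,8-diol (ring stereocentres as in 15, C8 epimer not assigned) F6. Acetylate only the less hindered allylic C2 hydroxyl (Ac2O 1.1 equiv, pyridine, 0 °C) to the 8-hydroxy-2-acetate (16 with C8 as carbinol) F7. Re-oxidise the C8 carbinol with Dess–Martin periodinane (NaHCO3, CH2Cl2) to give 16; 15 and step 10 are bypassed.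

## Further compounds

F1 | step 7 | 2,3-dimethoxy-5-(prop-2-en-1-yl)benzene-1,4-diol | C=CCc1cc(O)c(OC)c(OC)c1O
F2 | step 7 | 2,3,4-trimethoxy-6-(prop-2-en-1-yl)phenol | C=CCc1cc(OC)c(OC)c(OC)c1O
F3 | step 7 | 2,3,4,4-tetramethoxy-6-(prop-2-en-1-yl)cyclohexa-2,5-dien-1-one | C=CCC1=CC(OC)(OC)C(OC)=C(OC)C1=O
F4 | step 7 | (1S,5R,6R,7S)-1,3-dimethoxy-6-methyl-5-(prop-2-en-1-yl)-7-(3,4,5-trimethoxyphenyl)bicyclo[3.2.1]oct-3-ene-2,8-dione (enantiomer of 14) | C=CC[C@@]12C=C(OC)C(=O)[C@@](OC)(C1=O)[C@H](c1cc(OC)c(OC)c(OC)c1)[C@H]2C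
F5 | step 8 | (1R,5S,6S,7R)-3-hydroxy-1-methoxy-6-methyl-5-(prop-2-en-1-yl)-7-(3,4,5-trimethoxyphenyl)bicyclo[3.2.1]oct-3-ene-2,8-dione | C=CC[C@]12C=C(O)C(=O)[C@](OC)(C1=O)[C@@H](c1cc(OC)c(OC)c(OC)c1)[C@@H]2C
F6 | step 9 | 1,3-dimethoxy-6-methyl-5-(prop-2-en-1-yl)-7-(3,4,5-trimethoxyphenyl)bicyclo[3.2.1]oct-3-ene-2,8-diol (ring stereocentres as in 15, C8 epimer not assigned) | C=CC[C@]12C=C(OC)[C@@H](O)[C@](OC)(C1O)[C@@H](c1cc(OC)c(OC)c(OC)c1)[C@@H]2C
F7 | step 9 | 8-hydroxy-1,3-dimethoxy-6-methyl-5-(prop-2-en-1-yl)-7-(3,4,5-trimethoxyphenyl)bicyclo[3.2.1]oct-3-en-2-yl acetate (ring stereocentres as in 16, C8 epimer not assigned) | C=CC[C@]12C=C(OC)[C@@H](OC(C)=O)[C@](OC)(C1O)[C@@H](c1cc(OC)c(OC)c(OC)c1)[C@@H]2C
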